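**Plan**

1. Retrosynthesis: the C8–CH2 bond to the acylphloroglucinol is cut first (Friedel–Crafts benzylation by an 8-hydroxymethyl flavan). The flavan C4 methylene is then traced back to a C4 ketone (2,3-trans flavanonol). The C2–C3 bond of that chromanone is cut by putting the C3 oxygen into the ring, which gives a seven-membered 1,3-benzodioxepin-5-one, the cyclic acetal of 3,4-bis(benzyloxy)benzaldehyde with a 2,ω-dihydroxyacetophenone.
2. Forward: the A ring is present from the start and the B ring arrives with the aldehyde. The seven-membered ring O1–C2–O3–C3–C4(=O)–C4a–C8a is closed and then contracted to the six-membered pyranone (C2 moves from O3 to C3). The C4 oxygen is removed, C8 is hydroxymethylated through the bromide, the separately made acylphloroglucinol is joined, and the benzyl ethers are cleaved last.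
3. Enabling feature: acetal carbon C2 carries both ring oxygens (O1 of the A ring and O3) and the 3,4-dioxygenated B ring, so it ionises to an aryl-stabilised oxocarbenium ion O1=C2. The temporary C4 ketone makes the neighbouring ring carbon C3 an enol carbon. C3–C2 bond formation expels O3 from the ring and leaves it on C3 as the 3-hydroxyl.
4. Stereochemistry: C2 is set in the ring contraction by a chiral confined Brønsted acid acting on the planar oxocarbenium ion, so the racemic acetal converges on one enantiomer. C3 follows as the trans (diequatorial) partner, by the transition state and by enolisation next to the temporary ketone. Later steps touch neither centre, and the C4 centre formed on ketone reduction is erased.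

Key step: step 3

Remark: the flavan-3,4-diol of step 4 is drawn as its 3,4-trans isomer; its C4 configuration does not matter because C4 becomes a methylene group in step 5.

Step 1
Reactants: 1 1-[2,4-bis(benzyloxy)-6-hydroxyphenyl]ethan-1-one
Product: 3 1-[2,4-bis(benzyloxy)-6-hydroxyphenyl]-2-hydroxyethan-1-one, via dipotassium enolate phenoxide 2 (not isolated)
Conditions: KHMDS (2.2 equiv), THF, −78 °C; 2-(phenylsulfonyl)-3-phenyloxaziridine, −78 °C; AcOH
Reagents that add atoms: 2-(phenylsulfonyl)-3-phenyloxaziridine O=S(=O)(c1ccccc1)N1OC1c1ccccc1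
Why: Electrophilic α-hydroxylation of a ketone enolate with an N-sulfonyloxaziridine; two equivalents of base give the phenoxide/enolate dianion, the methyl group is the only enolisable position, and no stereocentre is formed.

Step 2
Reactants: 3 1-[2,4-bis(benzyloxy)-6-hydroxyphenyl]-2-hydroxyethan-1-one; 4 3,4-bis(benzyloxy)benzaldehyde
Product: 6 racemic 6,8-bis(benzyloxy)-2-[3,4-bis(benzyloxy)phenyl]-4H-1,3-benzodioxepin-5-one, via 3,4-bis(benzyloxy)benzaldehyde dimethyl acetal 5 (not isolated)
Conditions: 4, HC(OMe)3, PPTS (cat.), MeOH, rt, evaporate; then 3, PPTS (cat.), PhMe, 50 °C, reduced pressure (−MeOH)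
Reagents that add atoms: none
Why: Acid-catalysed transacetalisation, in which the dimethyl acetal exchanges with the primary hydroxyl and then with the hydrogen-bonded phenol of 3 to close the seven-membered mixed aryl alkyl acetal, driven by removal of methanol; the weak acid should not enolise the ketone, and the acetal carbon is formed racemic, which is of no consequence because it is ionised in step 3.

Step 3
Reactants: 6 racemic 6,8-bis(benzyloxy)-2-[3,4-bis(benzyloxy)phenyl]-4H-1,3-benzodioxepin-5-one
Product: 8 (2R,3R)-5,7-bis(benzyloxy)-2-[3,4-bis(benzyloxy)phenyl]-3-hydroxy-2,3-dihydro-4H-1-benzopyran-4-one, via aryloxocarbenium enediol 7 (not isolated)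
Conditions: chiral imidodiphosphorimidate Brønsted acid (5 mol %, antipode giving 2R fixed by a screen), CHCl3, 5 Å MS, 0 °C → rt
Reagents that add atoms: none
Why: Proposed new method: the confined chiral acid ionises the C2–O3 bond of the seven-membered acetal (ionisation towards the phenol oxygen O1 is reversible and leads nowhere) to the E aryloxocarbenium ion O1=C2, stabilised by the 3,4-bis(benzyloxy)phenyl ring and paired with the chiral anion, while the released α-hydroxy ketone enolises to the Z-enediol; C3 of the enol then adds to C2, so that C2 moves from O3 to C3 and O3 leaves the ring as the 3-hydroxyl (formal 1,2 O-to-C shift, seven- to six-membered). The closest known reaction types are the Mukaiyama-type aldol addition of enol derivatives to acetals, the acid-mediated O-to-C ring contraction of cyclic vinyl acetals (Petasis–Ferrier type, a 1,3-shift) and Prins-type cyclisations of aryl oxocarbenium ions under chiral confined-acid control; the 1,2-variant on an α-acetal-oxy ketone has not been shown. The chromanone ring closes by a 6-(enolendo)-endo-trig C–C bond formation. C2 is set by the chiral counter-anion, which selects one face of the planar oxocarbenium ion, so both enantiomers of 6 should converge on the 2R product; C3 is set relative to C2 by a chair-like transition state with the aryl group and O3 equatorial, and, being α to the ketone, any 2,3-cis isomer can equilibrate through the enol to the trans-diequatorial 3R isomer while the non-enolisable C2 is kept. The step needs C-attack by C3 rather than return to an acetal, which is secured because O–C recombination is reversible whereas C–C bond formation is not under these conditions, and it needs exclusion of water (molecular sieves) so that the cation is not hydrolysed.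

Step 4
Reactants: 8 (2R,3R)-5,7-bis(benzyloxy)-2-[3,4-bis(benzyloxy)phenyl]-3-hydroxy-2,3-dihydro-4H-1-benzopyran-4-one
Product: 9 (2R,3S,4R)-5,7-bis(benzyloxy)-2-[3,4-bis(benzyloxy)phenyl]-3,4-dihydro-2H-1-benzopyran-3,4-diol
Conditions: NaBH4, THF/EtOH, 0 °C
Reagents that add atoms: none
Why: Borohydride reduction of the aryl ketone to the benzylic alcohol; the new C4 centre (expected mainly 3,4-trans) is removed in the next step, and the short, cold, weakly basic conditions are chosen to avoid ring opening of the flavanonol.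

Step 5
Reactants: 9 (2R,3S,4R)-5,7-bis(benzyloxy)-2-[3,4-bis(benzyloxy)phenyl]-3,4-dihydro-2H-1-benzopyran-3,4-diol
Product: 10 (2R,3S)-5,7-bis(benzyloxy)-2-[3,4-bis(benzyloxy)phenyl]-3,4-dihydro-2H-1-benzopyran-3-ol (5,7,3',4'-tetra-O-benzyl-(+)-catechin)
Conditions: Et3SiH, TFA, CH2Cl2, −30 → 0 °C
Reagents that add atoms: none
Why: Ionic hydrogenation, in which the 4-hydroxyl ionises under acid to the 2,4,6-trioxygenated benzylic cation and this is reduced by triethylsilane, so the helper oxygen at C4 is removed while C2, C3 and the far less easily ionised C2–O1 bond are untouched.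

Step 6
Reactants: 10 (2R,3S)-5,7-bis(benzyloxy)-2-[3,4-bis(benzyloxy)phenyl]-3,4-dihydro-2H-1-benzopyran-3-ol
Product: 11 (2R,3S)-5,7-bis(benzyloxy)-2-[3,4-bis(benzyloxy)phenyl]-8-bromo-3,4-dihydro-2H-1-benzopyran-3-ol
Conditions: NBS, CH2Cl2, −78 → 0 °C
Reagents that add atoms: N-bromosuccinimide O=C1CCC(=O)N1Br
Why: Electrophilic aromatic bromination; of the two free A-ring positions, C8 (flanked by O1 and one benzyloxy group) reacts in preference to C6 (flanked by two benzyloxy groups), the usual selectivity of 5,7-di-O-benzyl flavan-3-ols.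

Step 7
Reactants: 11 (2R,3S)-5,7-bis(benzyloxy)-2-[3,4-bis(benzyloxy)phenyl]-8-bromo-3,4-dihydro-2H-1-benzopyran-3-ol
Product: 13 (2R,3S)-5,7-bis(benzyloxy)-2-[3,4-bis(benzyloxy)phenyl]-8-(hydroxymethyl)-3,4-dihydro-2H-1-benzopyran-3-ol, via dilithio alkoxide aryllithium 12 (not isolated)
Conditions: n-BuLi (2.2 equiv), THF, −78 °C; (CH2O)n, −78 °C → rt; H2O
Reagents that add atoms: formaldehyde (from paraformaldehyde) C=O
Why: The first equivalent of butyllithium deprotonates the 3-hydroxyl, the second effects bromine–lithium exchange (faster at −78 °C than benzylic deprotonation of the ethers), and the aryllithium adds to formaldehyde (hydroxymethylation of an aryllithium).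

Step 8
Reactants: 14 2,4-dihydroxy-6-methoxybenzaldehyde
Product: 15 5-methoxy-4-methylbenzene-1,3-diol
Conditions: H2 (3 bar), 10 % Pd/C, AcOH, rt
Reagents that add atoms: none
Why: Palladium-catalysed hydrogenolysis of an electron-rich hydroxybenzaldehyde through the benzylic alcohol to the methyl group (reductive deoxygenation).

Step 9
Reactants: 15 5-methoxy-4-methylbenzene-1,3-diol
Product: 17 1-(4,6-dihydroxy-2-methoxy-3-methylphenyl)-2-methylpropan-1-one, via ketiminium chloride 16 (not isolated)
Conditions: i-PrCN, ZnCl2, HCl (g), Et2O, 0 °C; then H2O, 100 °C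
Reagents that add atoms: isobutyronitrile CC(C)C#N; water O
Why: Houben–Hoesch acylation, in which the nitrilium electrophile attacks C6 of 15 (para to the 3-hydroxyl, flanked by OH and OMe) rather than the carbon between the two hydroxyls, as is usual for phloroglucinol monomethyl ethers, and hydrolysis of the ketiminium salt gives the ketone without cleaving the methyl ether.

Step 10
Reactants: 13 (2R,3S)-5,7-bis(benzyloxy)-2-[3,4-bis(benzyloxy)phenyl]-8-(hydroxymethyl)-3,4-dihydro-2H-1-benzopyran-3-ol; 17 1-(4,6-dihydroxy-2-methoxy-3-methylphenyl)-2-methylpropan-1-one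
Product: 18 1-[3-({(2R,3S)-5,7-bis(benzyloxy)-2-[3,4-bis(benzyloxy)phenyl]-3-hydroxy-3,4-dihydro-2H-1-benzopyran-8-yl}methyl)-2,4-dihydroxy-6-methoxy-5-methylphenyl]-2-methylpropan-1-one (5,7,3',4'-tetra-O-benzylpilosanol B)
Conditions: 17 (3 equiv), TsOH·H2O (5 mol %), MeCN/CH2Cl2, 0 °C
Reagents that add atoms: none
Why: Friedel–Crafts benzylation, in which the 2,4,6-trioxygenated benzylic alcohol ionises under mild acid and the cation is trapped at the only free ring carbon of the acylphloroglucinol, used in excess to suppress self-condensation with C6 of a second flavan; no stereocentre is involved.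

Step 11
Reactants: 18 5,7,3',4'-tetra-O-benzylpilosanol B
Product: 19 pilosanol B, 1-[3-({(2R,3S)-2-(3,4-dihydroxyphenyl)-3,5,7-trihydroxy-3,4-dihydro-2H-1-benzopyran-8-yl}methyl)-2,4-dihydroxy-6-methoxy-5-methylphenyl]-2-methylpropan-1-one
Conditions: H2 (1 atm), Pd(OH)2/C, THF/MeOH, rt
Reagents that add atoms: none
Why: Hydrogenolysis of the four benzyl ethers over palladium hydroxide; the hindered, hydrogen-bonded aryl ketone, the methyl ether, the diarylmethane and both stereocentres should not be affected.

**Compound list**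

1 | 1-[2,4-bis(benzyloxy)-6-hydroxyphenyl]ethan-1-one | CC(=O)c1c(O)cc(OCc2ccccc2)cc1OCc1ccccc1 | starting material
2 | dipotassium enolate phenoxide of 1 | [K+].[K+].C=C([O-])c1c([O-])cc(OCc2ccccc2)cc1OCc1ccccc1 | intermediate
3 | 1-[2,4-bis(benzyloxy)-6-hydroxyphenyl]-2-hydroxyethan-1-one | O=C(CO)c1c(O)cc(OCc2ccccc2)cc1OCc1ccccc1 | intermediate
4 | 3,4-bis(benzyloxy)benzaldehyde | O=Cc1ccc(OCc2ccccc2)c(OCc2ccccc2)c1 | starting material
5 | 3,4-bis(benzyloxy)benzaldehyde dimethyl acetal | COC(OC)c1ccc(OCc2ccccc2)c(OCc2ccccc2)c1 | intermediate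
6 | 6,8-bis(benzyloxy)-2-[3,4-bis(benzyloxy)phenyl]-4H-1,3-benzodioxepin-5-one, racemic at C2 | O=C1COC(c2ccc(OCc3ccccc3)c(OCc3ccccc3)c2)Oc2cc(OCc3ccccc3)cc(OCc3ccccc3)c12 | intermediate
7 | aryloxocarbenium ion O1=C2 carrying the Z-enediol side chain (cation of the ion pair with the catalyst anion) | O/C=C(\O)c1c(OCc2ccccc2)cc(OCc2ccccc2)cc1[O+]=Cc1ccc(OCc2ccccc2)c(OCc2ccccc2)c1 | intermediate
8 | (2R,3R)-5,7-bis(benzyloxy)-2-[3,4-bis(benzyloxy)phenyl]-3-hydroxy-2,3-dihydro-4H-1-benzopyran-4-one | c1c(OCc2ccccc2)cc(OCc2ccccc2)c2c1O[C@H](c1ccc(OCc3ccccc3)c(OCc3ccccc3)c1)[C@@H](O)C2=O | intermediate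
9 | (2R,3S,4R)-5,7-bis(benzyloxy)-2-[3,4-bis(benzyloxy)phenyl]-3,4-dihydro-2H-1-benzopyran-3,4-diol | c1c(OCc2ccccc2)cc(OCc2ccccc2)c2c1O[C@H](c1ccc(OCc3ccccc3)c(OCc3ccccc3)c1)[C@@H](O)[C@@H]2O | intermediate
10 | (2R,3S)-5,7-bis(benzyloxy)-2-[3,4-bis(benzyloxy)phenyl]-3,4-dihydro-2H-1-benzopyran-3-ol | c1c(OCc2ccccc2)cc(OCc2ccccc2)c2c1O[C@H](c1ccc(OCc3ccccc3)c(OCc3ccccc3)c1)[C@@H](O)C2 | intermediate
11 | (2R,3S)-5,7-bis(benzyloxy)-2-[3,4-bis(benzyloxy)phenyl]-8-bromo-3,4-dihydro-2H-1-benzopyran-3-ol | Brc1c(OCc2ccccc2)cc(OCc2ccccc2)c2c1O[C@H](c1ccc(OCc3ccccc3)c(OCc3ccccc3)c1)[C@@H](O)C2 | intermediate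
12 | 8-lithio lithium 3-alkoxide of 10 | [Li]c1c(OCc2ccccc2)cc(OCc2ccccc2)c2c1O[C@H](c1ccc(OCc3ccccc3)c(OCc3ccccc3)c1)[C@@H](O[Li])C2 | intermediate
13 | (2R,3S)-5,7-bis(benzyloxy)-2-[3,4-bis(benzyloxy)phenyl]-8-(hydroxymethyl)-3,4-dihydro-2H-1-benzopyran-3-ol | OCc1c(OCc2ccccc2)cc(OCc2ccccc2)c2c1O[C@H](c1ccc(OCc3ccccc3)c(OCc3ccccc3)c1)[C@@H](O)C2 | intermediate
14 | 2,4-dihydroxy-6-methoxybenzaldehyde | COc1cc(O)cc(O)c1C=O | starting material
15 | 5-methoxy-4-methylbenzene-1,3-diol | COc1cc(O)cc(O)c1C | intermediate
16 | 1-(4,6-dihydroxy-2-methoxy-3-methylphenyl)-2-methylpropan-1-iminium chloride | COc1c(C)c(O)cc(O)c1C(=[NH2+])C(C)C.[Cl-] | intermediate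
17 | 1-(4,6-dihydroxy-2-methoxy-3-methylphenyl)-2-methylpropan-1-one | COc1c(C)c(O)cc(O)c1C(=O)C(C)C | intermediate
18 | 5,7,3',4'-tetra-O-benzylpilosanol B, (2R,3S) | COc1c(C)c(O)c(Cc2c(OCc3ccccc3)cc(OCc3ccccc3)c3c2O[C@H](c2ccc(OCc4ccccc4)c(OCc4ccccc4)c2)[C@@H](O)C3)c(O)c1C(=O)C(C)C | intermediate
19 | pilosanol B, (2R,3S) | COc1c(C)c(O)c(Cc2c(O)cc(O)c3c2O[C@H](c2ccc(O)c(O)c2)[C@@H](O)C3)c(O)c1C(=O)C(C)C | target

**Step count and risks**

Total number of steps: 11. Longest linear sequence: 9 steps (steps 1–7, 10 and 11).

Steps most likely to fail: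

1. Step 3 (Proposed new method). The strongly stabilised oxocarbenium ion may pair only loosely with the chiral anion, so that C–C bond formation proceeds with poor facial selectivity. Enolisation of the hindered aryl ketone may also be so slow that hydrolysis or oligomerisation of the cation takes over. The fallback uses known chemistry, sets out from 1 and 4, and returns at 8. Compound 1 is protected at the phenol as its methoxymethyl ether, 1-[2,4-bis(benzyloxy)-6-(methoxymethoxy)phenyl]ethan-1-one F1 (MOMCl, NaH, DMF). Claisen–Schmidt condensation of F1 with 4 (KOH, EtOH) gives the E chalcone F2. Juliá–Colonna epoxidation (poly-leucine of the configuration that gives the (2R,3S)-epoxide, urea–H2O2, DBU, THF) gives the epoxy ketone F3. Methanolic HCl removes the MOM group and the freed phenol opens the epoxide at the benzylic carbon with inversion, which gives 8; the route continues with step 4.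

2. Step 2. Closure of the seven-membered mixed acetal may stop at open-chain or oligomeric acetals because the hydrogen-bonded phenol is a poor nucleophile. The fallback sets out from 3 and 4 and returns at 6. A reductive etherification (Et3SiH, cat. TMSOTf, CH2Cl2) joins the primary hydroxyl of 3 to the aldehyde carbon of 4 as the 3,4-bis(benzyloxy)benzyl ether F4. Oxidation of this electron-rich benzyl ether with DDQ in dry CH2Cl2 over molecular sieves generates the benzylic oxocarbenium ion, which the neighbouring phenol traps to close 6 (oxidative acetal formation from a p-alkoxybenzyl ether).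

3. Step 10. The benzylic cation may be consumed by self-condensation with C6 of a second flavan, or the acid may start to open the pyran ring, before the less nucleophilic acylphloroglucinol reacts. The fallback reverses the polarity, sets out from 17 and 10, and returns at 18. A Mannich reaction of 17 (Me2NH, CH2O, EtOH) at its only free ring carbon gives the Mannich base F5. Heating F5 with 10 in dioxane releases dimethylamine and forms the o-quinone methide of the acylphloroglucinol, which alkylates C8 of 10 (the position that also reacts in step 6) to give 18; steps 6 and 7 are then not needed.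

Further compounds

F1 | step 3 | 1-[2,4-bis(benzyloxy)-6-(methoxymethoxy)phenyl]ethan-1-one | CC(=O)c1c(OCOC)cc(OCc2ccccc2)cc1OCc1ccccc1
F2 | step 3 | (E)-1-[2,4-bis(benzyloxy)-6-(methoxymethoxy)phenyl]-3-[3,4-bis(benzyloxy)phenyl]prop-2-en-1-one | O=C(/C=C/c1ccc(OCc2ccccc2)c(OCc2ccccc2)c1)c1c(OCOC)cc(OCc2ccccc2)cc1OCc1ccccc1
F3 | step 3 | [(2R,3S)-3-[3,4-bis(benzyloxy)phenyl]oxiran-2-yl][2,4-bis(benzyloxy)-6-(methoxymethoxy)phenyl]methanone | O=C(c1c(OCOC)cc(OCc2ccccc2)cc1OCc1ccccc1)[C@@H]1O[C@H]1c1ccc(OCc2ccccc2)c(OCc2ccccc2)c1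
F4 | step 2 | 1-[2,4-bis(benzyloxy)-6-hydroxyphenyl]-2-{[3,4-bis(benzyloxy)benzyl]oxy}ethan-1-one | O=C(COCc1ccc(OCc2ccccc2)c(OCc2ccccc2)c1)c1c(O)cc(OCc2ccccc2)cc1OCc1ccccc1
F5 | step 10 | 1-{3-[(dimethylamino)methyl]-2,4-dihydroxy-6-methoxy-5-methylphenyl}-2-methylpropan-1-one | COc1c(C)c(O)c(CN(C)C)c(O)c1C(=O)C(C)C
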